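## The problem

The target is a flavonol with no stereocentre, so every difficulty is one of position and chemoselectivity. Ring A (C4a to C8a) is fused to the pyranone ring C (O1, C2, C3, C4), and C2 carries ring B. Ring A bears oxygen at C8a, C8, C7 and C5 and only C6 is free, so electrophilic routes to a ring A ketone meet a choice between nearly equivalent positions. Three oxygens must end as free hydroxyls (C3, C5, C2') beside three methyl ethers (C7, C8, C4'), which rules out any global ether cleavage. The free flavonol is fragile: the enolic 3-OH is oxidised in base and air, and C2 of the pyranone is open to hydroxide, so the hydroxyls should be released last and under neutral conditions. The C3 oxygen is best carried in with the carbon chain and not added by oxidising a finished flavone. The enabling feature is that C8a and C4a are neighbouring ring A carbons bearing O1 and the C4 carbonyl, flanked by the C8 methoxy group and the C5 oxygen. This is the footprint of an aryne across C8a–C4a that takes up an oxygen nucleophile at one end and an acyl electrophile at the other, with the C5 substituent available to tell the two ends apart.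

## Retrosynthesis

Target 18 to 17. The O–CH2Ph bonds at O3 and O2' are cut. Benzyl is chosen because hydrogenolysis is neutral, spares the methyl ethers and can be the last step. The forward reaction must only avoid reducing the C2=C3 bond.

17 to 16. The S–O bond of a C5 sulfonate is cut. The C5 oxygen is carried as a sulfonate because it is the control element of the aryne step. The forward reaction must cleave at sulfur without opening ring C.

16 to 8 and 14. The bonds O1–C8a and C4–C4a are cut together, which removes ring C and gives an ortho-silylaryl triflate (8) and a ring B beta-keto ester (14).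
- Against the neighbouring cuts: cuts at O1–C2 or C2–C3 (diketone cyclisation, chalcone oxidation) need a ring A acetophenone with four oxygens in defined positions. The aryne cut needs only a catechol derivative whose positions follow from ortho relationships.
- Demands on the forward reaction: the ketone oxygen of the enolate, not its carbon, must add to the aryne; it must add at C8a and not C4a; and the C4a anion must acylate on the ester before it is lost.
- Choice of the C5 group: a triflate would be the strongest director, but an aryl anion ortho to a triflate is expected to expel it (giving a second aryne) or to undergo a thia-Fries shift faster than it can acylate. The C5 oxygen is therefore carried as a tosylate. It is still a stronger sigma-acceptor than methoxy and a far poorer leaving group. A triflate remains only at C4a, where it must leave.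

14 to 11 and 12. The C2–C3 bond (flavone numbering) is cut. This is acylation of the enolate of methyl benzyloxyacetate (12) by the acid chloride 13 of acid 11. It brings in C3 with its oxygen already protected and C4 as the ester. The forward reaction must be C-acylation and must stop after one acylation.

11 to 9. The benzyl ether and the ester are cut, leading back to methyl 2-hydroxy-4-methoxybenzoate (9), which holds all of ring B.

8 to 5. The C8a–Si bond and the O–S bond of the triflate are cut. Both come from one sequence on bromophenol 5: O-silylation, bromine–lithium exchange, silyl shift from oxygen to carbon, and triflation of the phenoxide. This places silicon and the leaving group on adjacent carbons without ambiguity.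

5 to 4 to 2 to 1. The C–Br bond, then the aryl C–O bond made by Baeyer–Villiger oxidation, then the O–Ts bond are cut, ending at 2-hydroxy-4,5-dimethoxybenzaldehyde (1).
- Mapping: the ring carbon bearing the formyl group of 1 becomes C4a, the phenol oxygen of 1 becomes O5, and the CH between the new hydroxyl and a methoxy group becomes C8a.
- Tosylating first differentiates the two catechol oxygens before they exist as a free, oxidisable catechol.
- The bromination is asked to go to the only position ortho to the free hydroxyl.

## Roads not taken

Alternative 1: The cut is C2–C1'. Ring B would be tied to O3 through a formaldehyde acetal to O2', giving 5-benzyloxy-7,8-dimethoxy-3-[(2-bromo-5-methoxyphenoxy)methoxy]chromone A1. Zerovalent palladium, formed from Pd(OAc)2 and PCy3·HBF4 with K2CO3 and pivalic acid, would insert into C1'–Br and arylate the chromone C2–H. This closes a seven-membered dioxepine and gives the methylene-bridged flavonol A2.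
- Merits: the tether fixes the site of arylation and masks 3-OH and 2'-OH with one carbon. Every reaction type is established, which the chosen plan cannot claim for its key step.
- Weak points: the 3-hydroxychromone of ring A must first be made from a tetraoxygenated acetophenone, which is the regiochemical problem the chosen plan avoids. The mixed enol/aryl acetal is awkward to make and to cleave next to three methyl ethers. The closure passes through a strained palladacycle to a twisted biaryl.
- Comparison: the plan is longer and less convergent. The chosen plan sets against it a single step that closes ring C from two simple fragments.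

Alternative 2: The cuts are C4a–C4, C4–C3 and O1–C2. 3-Benzyloxy-2-iodo-5,6-dimethoxyphenol A3, carbon monoxide and 2-benzyloxy-1-ethynyl-4-methoxybenzene A4 would combine under PdCl2(PPh3)2 in diethylamine to give the 3-unsubstituted flavone A5.
- Merits: the carbonylative coupling and cyclisation are well known, and ring A regiochemistry is fixed in A3, so no aryne regiochemistry has to be won. In reliability of the core step this road is better.
- Weak points: A5 lacks the C3 oxygen, so a late oxidation of an electron-rich flavone is needed. Iodination to A3 must go between OH and OBn and not para to the hydroxyl. Five-membered closure to an aurone competes.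
- Comparison: the chosen plan sets against it the C3 oxygen carried from the start and a ring A whose positions follow from ortho chemistry.

Alternative 3: The cuts are C1'–C2' and C5'–C6'. Ring B would be built by cycloaddition of 3,5-bis(benzyloxy)-2-ethynyl-7,8-dimethoxychromone A6 with 1,3-dimethoxy-1-(trimethylsilyloxy)buta-1,3-diene A7. Loss of methanol and of the silyl group would give the 2'-hydroxy flavone A8.
- Merits: diene polarity sets the 2'-OH/4'-OMe pattern, and the 2'-hydroxyl emerges free and distinct from the others.
- Weak points: A6 presupposes the whole ring A/ring C problem solved and then needs an ethynyl group at C2. The conjugated terminal alkyne is a weak dienophile, and simple conjugate addition of the diene terminus can stop short of ring closure.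
- Comparison: ring B is the one part that can be bought with its substituents in place, so building it is poor economy. This road is more reliable only in the regiochemistry of ring B, which the chosen plan gets from a purchased benzoate.

Key step: step 7

Assumption: the alpha-carbon of 14 is used as the racemate because it becomes trigonal in step 7; compounds 1, 9 and 12 are taken as purchasable.

## Route

Step 1
Reactants: 1 2-hydroxy-4,5-dimethoxybenzaldehyde
Product: 2 2-formyl-4,5-dimethoxyphenyl 4-methylbenzenesulfonate
Conditions: TsCl, Et3N, cat. DMAP, CH2Cl2, 0 °C to rt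
Reagents that add atoms: 4-toluenesulfonyl chloride, Cc1ccc(S(=O)(=O)Cl)cc1
Why: Sulfonylation of the only hydroxyl; doing it first fixes which catechol oxygen will become O5.

Step 2
Reactants: 2 2-formyl-4,5-dimethoxyphenyl 4-methylbenzenesulfonate
Product: 4 2-hydroxy-4,5-dimethoxyphenyl 4-methylbenzenesulfonate, via aryl formate 3 (not isolated)
Conditions: mCPBA, CH2Cl2, rt; then MeOH, cat. K2CO3, 0 °C
Reagents that add atoms: 3-chloroperbenzoic acid (mCPBA), O=C(OO)c1cccc(Cl)c1
Why: Baeyer–Villiger (Dakin-type) oxidation in which the aryl group, activated by the para methoxy group, migrates in preference to hydride; mild methanolysis removes the formate and leaves the tosylate, and a tosyl shift between the two oxygens would be degenerate because the dimethoxycatechol core is symmetric.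

Step 3
Reactants: 4 2-hydroxy-4,5-dimethoxyphenyl 4-methylbenzenesulfonate
Product: 5 3-bromo-2-hydroxy-4,5-dimethoxyphenyl 4-methylbenzenesulfonate
Conditions: NBS, MeCN, −20 to 0 °C
Reagents that add atoms: N-bromosuccinimide, O=C1CCC(=O)N1Br
Why: Electrophilic aromatic bromination; the only free position ortho to the hydroxyl (para is blocked) is also ortho to a methoxy group, while the other ring CH is meta to the hydroxyl and next to the deactivating tosyloxy group.

Step 4
Reactants: 5 3-bromo-2-hydroxy-4,5-dimethoxyphenyl 4-methylbenzenesulfonate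
Product: 8 4,5-dimethoxy-2-(trifluoromethylsulfonyloxy)-3-(trimethylsilyl)phenyl 4-methylbenzenesulfonate, via trimethylsilyl ether 6 (not isolated), via lithium phenoxide 7 (not isolated)
Conditions: HMDS, THF, 65 °C, then evaporation; n-BuLi, THF, −100 to −78 °C; Tf2O, −78 to 0 °C
Reagents that add atoms: hexamethyldisilazane, C[Si](C)(C)N[Si](C)(C)C; trifluoromethanesulfonic anhydride, O=S(=O)(OS(=O)(=O)C(F)(F)F)C(F)(F)F
Why: Standard entry to ortho-silylaryl triflates by O-silylation, bromine–lithium exchange, 1,3-shift of silicon from oxygen to carbon (retro-Brook rearrangement) and triflation of the phenoxide; exchange at bromine is expected to outrun attack of n-BuLi on the sulfonate at −100 °C, and the aryllithium is meta to the tosylate and cannot expel it.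

Step 5
Reactants: 9 methyl 2-hydroxy-4-methoxybenzoate
Product: 11 2-(benzyloxy)-4-methoxybenzoic acid, via methyl ester 10 (not isolated)
Conditions: BnBr, K2CO3, DMF, 60 °C; then aq. NaOH, MeOH, 60 °C; HCl
Reagents that add atoms: benzyl bromide, BrCc1ccccc1; sodium hydroxide, [Na+].[OH-]
Why: Williamson etherification of the hydrogen-bonded phenol, then saponification in the same pot; the benzyl ether is stable to hydroxide.

Step 6
Reactants: 11 2-(benzyloxy)-4-methoxybenzoic acid; 12 methyl 2-(benzyloxy)acetate
Product: 14 methyl 2-(benzyloxy)-3-[2-(benzyloxy)-4-methoxyphenyl]-3-oxopropanoate (racemic), via acid chloride 13 (not isolated)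
Conditions: (COCl)2, cat. DMF, CH2Cl2, 0 °C to rt, evaporation; 12, LiN(SiMe3)2 (2.1 equiv), THF, −78 °C, then 13, −78 to −30 °C; AcOH
Reagents that add atoms: none
Why: Crossed Claisen-type C-acylation of a preformed lithium ester enolate by an acid chloride; the second equivalent of base deprotonates 14 as it forms and prevents a second acylation.

Step 7
Reactants: 8 4,5-dimethoxy-2-(trifluoromethylsulfonyloxy)-3-(trimethylsilyl)phenyl 4-methylbenzenesulfonate; 14 methyl 2-(benzyloxy)-3-[2-(benzyloxy)-4-methoxyphenyl]-3-oxopropanoate
Product: 16 3-(benzyloxy)-2-[2-(benzyloxy)-4-methoxyphenyl]-7,8-dimethoxy-4-oxo-4H-chromen-5-yl 4-methylbenzenesulfonate, via aryne 15 (not isolated)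
Conditions: CsF (4 equiv), THF, 65 °C, slow addition of 8
Reagents that add atoms: none
Why: Proposed new method: fluoride attacks silicon of 8 and the C8a carbanion expels the C4a triflate to give aryne 15; the ketone oxygen of the chelated cesium enolate of 14 adds to C8a, and the C4a aryl anion attacks the cis-held methyl ester, closing ring C by a 6-exo-trig addition–elimination with loss of methoxide. The closest known reaction is the CsF-mediated annulation of methyl salicylates with arynes to xanthones in THF, with the phenoxide replaced here by a beta-keto ester enolate. O1–C8a and C4–C4a are formed and no stereocentre is created. Three selectivities are needed: arylation at oxygen and not at carbon, attack at C8a and not C4a, and acylation of the anion before it is lost. The enolate carbon is fully substituted (benzyloxy, ester, aroyl), so C-arylation would have to build a quaternary centre, while the U-shaped cesium chelate presents the ketone oxygen and holds the ester beside the carbon where the anion develops. Attack at C8a puts the anion next to the tosyloxy group, the stronger sigma-acceptor of the two flanking oxygen substituents, and keeps the incoming enolate away from the bulkier sulfonate. A tosylate and not a triflate sits at C5 because an anion ortho to a triflate would expel it or rearrange before acylating; THF is used in place of acetonitrile so that solvent does not protonate the anion.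

Step 8
Reactants: 16 3-(benzyloxy)-2-[2-(benzyloxy)-4-methoxyphenyl]-7,8-dimethoxy-4-oxo-4H-chromen-5-yl 4-methylbenzenesulfonate
Product: 17 3-(benzyloxy)-2-[2-(benzyloxy)-4-methoxyphenyl]-5-hydroxy-7,8-dimethoxy-4H-chromen-4-one
Conditions: KOH, THF–MeOH–H2O, 50 °C; then aq. HCl
Reagents that add atoms: none
Why: Hydrolysis of an aryl sulfonate by attack at sulfur (S–O cleavage), helped by the peri-chelated 5-phenoxide as leaving group; C2 of the 3-benzyloxy-2-aryl pyranone is hindered and should not be opened under these mild conditions.

Step 9
Reactants: 17 3-(benzyloxy)-2-[2-(benzyloxy)-4-methoxyphenyl]-5-hydroxy-7,8-dimethoxy-4H-chromen-4-one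
Product: 18 3,5-dihydroxy-2-(2-hydroxy-4-methoxyphenyl)-7,8-dimethoxy-4H-chromen-4-one (3,5,2'-trihydroxy-7,8,4'-trimethoxyflavone)
Conditions: H2 (1 atm), Pd/C (palladium on carbon), EtOAc–MeOH, rt
Reagents that add atoms: none
Why: Hydrogenolysis of both O-benzyl ethers; the methyl ethers, the tetrasubstituted C2=C3 bond and the carbonyl are not reduced under these conditions.

## Compound list

1 | 2-hydroxy-4,5-dimethoxybenzaldehyde | COc1cc(O)c(C=O)cc1OC | starting material
2 | 2-formyl-4,5-dimethoxyphenyl 4-methylbenzenesulfonate | COc1cc(OS(=O)(=O)c2ccc(C)cc2)c(C=O)cc1OC | intermediate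
3 | 4,5-dimethoxy-2-(tosyloxy)phenyl formate (not isolated) | COc1cc(OS(=O)(=O)c2ccc(C)cc2)c(OC=O)cc1OC | intermediate
4 | 2-hydroxy-4,5-dimethoxyphenyl 4-methylbenzenesulfonate | COc1cc(OS(=O)(=O)c2ccc(C)cc2)c(O)cc1OC | intermediate
5 | 3-bromo-2-hydroxy-4,5-dimethoxyphenyl 4-methylbenzenesulfonate | COc1cc(OS(=O)(=O)c2ccc(C)cc2)c(O)c(Br)c1OC | intermediate
6 | 3-bromo-4,5-dimethoxy-2-(trimethylsilyloxy)phenyl 4-methylbenzenesulfonate (not isolated) | COc1cc(OS(=O)(=O)c2ccc(C)cc2)c(O[Si](C)(C)C)c(Br)c1OC | intermediate
7 | lithium 3,4-dimethoxy-6-(tosyloxy)-2-(trimethylsilyl)phenolate (not isolated) | [Li+].COc1cc(OS(=O)(=O)c2ccc(C)cc2)c([O-])c([Si](C)(C)C)c1OC | intermediate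
8 | 4,5-dimethoxy-2-(trifluoromethylsulfonyloxy)-3-(trimethylsilyl)phenyl 4-methylbenzenesulfonate | COc1cc(OS(=O)(=O)c2ccc(C)cc2)c(OS(=O)(=O)C(F)(F)F)c([Si](C)(C)C)c1OC | intermediate
9 | methyl 2-hydroxy-4-methoxybenzoate | COC(=O)c1ccc(OC)cc1O | starting material
10 | methyl 2-(benzyloxy)-4-methoxybenzoate (not isolated) | COC(=O)c1ccc(OC)cc1OCc1ccccc1 | intermediate
11 | 2-(benzyloxy)-4-methoxybenzoic acid | OC(=O)c1ccc(OC)cc1OCc1ccccc1 | intermediate
12 | methyl 2-(benzyloxy)acetate | COC(=O)COCc1ccccc1 | starting material
13 | 2-(benzyloxy)-4-methoxybenzoyl chloride (not isolated) | O=C(Cl)c1ccc(OC)cc1OCc1ccccc1 | intermediate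
14 | methyl 2-(benzyloxy)-3-[2-(benzyloxy)-4-methoxyphenyl]-3-oxopropanoate (racemic) | COC(=O)C(OCc1ccccc1)C(=O)c1ccc(OC)cc1OCc1ccccc1 | intermediate
15 | 3,4-dimethoxy-6-(tosyloxy)benzyne (1,2-didehydrobenzene, not isolated) | COC1=C(OC)C#CC(OS(=O)(=O)c2ccc(C)cc2)=C1 | intermediate
16 | 3-(benzyloxy)-2-[2-(benzyloxy)-4-methoxyphenyl]-7,8-dimethoxy-4-oxo-4H-chromen-5-yl 4-methylbenzenesulfonate | COc1ccc(-c2oc3c(OC)c(OC)cc(OS(=O)(=O)c4ccc(C)cc4)c3c(=O)c2OCc2ccccc2)c(OCc2ccccc2)c1 | intermediate
17 | 3-(benzyloxy)-2-[2-(benzyloxy)-4-methoxyphenyl]-5-hydroxy-7,8-dimethoxy-4H-chromen-4-one | COc1ccc(-c2oc3c(OC)c(OC)cc(O)c3c(=O)c2OCc2ccccc2)c(OCc2ccccc2)c1 | intermediate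
18 | 3,5-dihydroxy-2-(2-hydroxy-4-methoxyphenyl)-7,8-dimethoxy-4H-chromen-4-one | COc1ccc(-c2oc3c(OC)c(OC)cc(O)c3c(=O)c2O)c(O)c1 | target

## Step count and risks

Total steps: 9. Longest linear sequence: 7 (steps 1, 2, 3, 4, 7, 8, 9).

**Step 7 (key step, proposed new method).**
- What may go wrong: carbon arylation of the enolate, after which the aryl anion adds to the ketone and the four-membered alkoxide fragments (insertion of the aryne into the C–C bond). Second, addition of the enolate oxygen to C4a instead of C8a, because the pull of the tosyloxy group over the methoxy group is modest. Third, protonation of the C4a anion before ring closure.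
- Fallback (known chemistry): it sets out from acid 11 as its chloride 13 and returns to the route at 18. Chloride 13 acylates purchased 1-(2-hydroxy-3,4,6-trimethoxyphenyl)ethanone F1 in pyridine to give 2-acetyl-3,5,6-trimethoxyphenyl 2-(benzyloxy)-4-methoxybenzoate F2. Baker–Venkataraman acyl shift (KOH, pyridine) gives 1-[2-(benzyloxy)-4-methoxyphenyl]-3-(2-hydroxy-3,4,6-trimethoxyphenyl)propane-1,3-dione F3. Acid-catalysed cyclodehydration gives 2-[2-(benzyloxy)-4-methoxyphenyl]-5,7,8-trimethoxy-4H-chromen-4-one F4. Epoxidation of C2=C3 with dimethyldioxirane and acid-induced opening gives 2-[2-(benzyloxy)-4-methoxyphenyl]-3-hydroxy-5,7,8-trimethoxy-4H-chromen-4-one F5. BCl3 in CH2Cl2 then removes the 2'-benzyl ether and the carbonyl-chelated 5-methyl ether to give 18.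

**Step 4.**
- What may go wrong: attack of n-BuLi at the sulfonate sulfur, or tosyl transfer to the neighbouring lithium phenoxide before triflation, which would scramble the two sulfonates.
- Fallback: it sets out from 1 and returns at 8, with the sulfonates installed after the organolithium step. Bromination of 1 gives 3-bromo-2-hydroxy-4,5-dimethoxybenzaldehyde F6. Dakin oxidation (H2O2, NaOH) gives 3-bromo-4,5-dimethoxybenzene-1,2-diol F7. HMDS gives 3-bromo-4,5-dimethoxy-1,2-bis(trimethylsilyloxy)benzene F8. n-BuLi with silyl shift and aqueous work-up gives 4,5-dimethoxy-3-(trimethylsilyl)benzene-1,2-diol F9. One equivalent of TsCl at low temperature sulfonylates the hydroxyl remote from the silyl group to give 2-hydroxy-4,5-dimethoxy-3-(trimethylsilyl)phenyl 4-methylbenzenesulfonate F10. Tf2O and pyridine then give 8.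

**Step 6.**
- What may go wrong: O-acylation of the ester enolate, or self-condensation of 12, in competition with C-acylation by the hindered, electron-rich acid chloride.
- Fallback: it sets out from 13 and returns at 14. Potassium methyl malonate with MgCl2 and Et3N, then decarboxylation, gives methyl 3-[2-(benzyloxy)-4-methoxyphenyl]-3-oxopropanoate F11. Diazo transfer (4-acetamidobenzenesulfonyl azide, Et3N) gives methyl 3-[2-(benzyloxy)-4-methoxyphenyl]-2-diazo-3-oxopropanoate F12. O–H insertion of the carbenoid from Rh2(OAc)4 into benzyl alcohol gives 14.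

**Step 8.**
- What may go wrong: addition of hydroxide or methoxide at C2 with opening of ring C, in competition with slow attack at the sulfonate sulfur.
- Fallback: it sets out from 16 and returns at 18 by reversing the order of the last two steps. Hydrogenolysis of 16 gives 3-hydroxy-2-(2-hydroxy-4-methoxyphenyl)-7,8-dimethoxy-4-oxo-4H-chromen-5-yl 4-methylbenzenesulfonate F13. In degassed aqueous KOH this is present as the flavonolate, whose negative charge shields C2 from nucleophiles, so hydroxide should cleave only the sulfonate and give 18.

## Further compounds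

F1 | step 7 | 1-(2-hydroxy-3,4,6-trimethoxyphenyl)ethanone (purchased) | CC(=O)c1c(O)c(OC)c(OC)cc1OC
F2 | step 7 | 2-acetyl-3,5,6-trimethoxyphenyl 2-(benzyloxy)-4-methoxybenzoate | CC(=O)c1c(OC(=O)c2ccc(OC)cc2OCc2ccccc2)c(OC)c(OC)cc1OC
F3 | step 7 | 1-[2-(benzyloxy)-4-methoxyphenyl]-3-(2-hydroxy-3,4,6-trimethoxyphenyl)propane-1,3-dione | COc1ccc(C(=O)CC(=O)c2c(O)c(OC)c(OC)cc2OC)c(OCc2ccccc2)c1
F4 | step 7 | 2-[2-(benzyloxy)-4-methoxyphenyl]-5,7,8-trimethoxy-4H-chromen-4-one | COc1ccc(-c2cc(=O)c3c(OC)cc(OC)c(OC)c3o2)c(OCc2ccccc2)c1
F5 | step 7 | 2-[2-(benzyloxy)-4-methoxyphenyl]-3-hydroxy-5,7,8-trimethoxy-4H-chromen-4-one | COc1ccc(-c2oc3c(OC)c(OC)cc(OC)c3c(=O)c2O)c(OCc2ccccc2)c1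
F6 | step 4 | 3-bromo-2-hydroxy-4,5-dimethoxybenzaldehyde | COc1cc(C=O)c(O)c(Br)c1OC
F7 | step 4 | 3-bromo-4,5-dimethoxybenzene-1,2-diol | COc1cc(O)c(O)c(Br)c1OC
F8 | step 4 | 3-bromo-4,5-dimethoxy-1,2-bis(trimethylsilyloxy)benzene | COc1cc(O[Si](C)(C)C)c(O[Si](C)(C)C)c(Br)c1OC
F9 | step 4 | 4,5-dimethoxy-3-(trimethylsilyl)benzene-1,2-diol | COc1cc(O)c(O)c([Si](C)(C)C)c1OC
F10 | step 4 | 2-hydroxy-4,5-dimethoxy-3-(trimethylsilyl)phenyl 4-methylbenzenesulfonate | COc1cc(OS(=O)(=O)c2ccc(C)cc2)c(O)c([Si](C)(C)C)c1OC
F11 | step 6 | methyl 3-[2-(benzyloxy)-4-methoxyphenyl]-3-oxopropanoate | COC(=O)CC(=O)c1ccc(OC)cc1OCc1ccccc1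
F12 | step 6 | methyl 3-[2-(benzyloxy)-4-methoxyphenyl]-2-diazo-3-oxopropanoate | COC(=O)C(=[N+]=[N-])C(=O)c1ccc(OC)cc1OCc1ccccc1
F13 | step 8 | 3-hydroxy-2-(2-hydroxy-4-methoxyphenyl)-7,8-dimethoxy-4-oxo-4H-chromen-5-yl 4-methylbenzenesulfonate | COc1ccc(-c2oc3c(OC)c(OC)cc(OS(=O)(=O)c4ccc(C)cc4)c3c(=O)c2O)c(O)c1
A1 | alternative 1 | 5-(benzyloxy)-3-[(2-bromo-5-methoxyphenoxy)methoxy]-7,8-dimethoxy-4H-chromen-4-one | COc1ccc(Br)c(OCOc2coc3c(OC)c(OC)cc(OCc4ccccc4)c3c2=O)c1
A2 | alternative 1 | 5-O-benzyl flavonol with O3 and O2' joined by a methylene bridge (dioxepine-fused) | COc1ccc2c(c1)OCOc1c-2oc2c(OC)c(OC)cc(OCc3ccccc3)c2c1=O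
A3 | alternative 2 | 3-(benzyloxy)-2-iodo-5,6-dimethoxyphenol | COc1cc(OCc2ccccc2)c(I)c(O)c1OC
A4 | alternative 2 | 2-(benzyloxy)-1-ethynyl-4-methoxybenzene | C#Cc1ccc(OC)cc1OCc1ccccc1
A5 | alternative 2 | 5-(benzyloxy)-2-[2-(benzyloxy)-4-methoxyphenyl]-7,8-dimethoxy-4H-chromen-4-one | COc1ccc(-c2cc(=O)c3c(OCc4ccccc4)cc(OC)c(OC)c3o2)c(OCc2ccccc2)c1
A6 | alternative 3 | 3,5-bis(benzyloxy)-2-ethynyl-7,8-dimethoxy-4H-chromen-4-one | C#Cc1oc2c(OC)c(OC)cc(OCc3ccccc3)c2c(=O)c1OCc1ccccc1
A7 | alternative 3 | 1,3-dimethoxy-1-(trimethylsilyloxy)buta-1,3-diene | C=C(OC)C=C(OC)O[Si](C)(C)C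
A8 | alternative 3 | 3,5-bis(benzyloxy)-2-(2-hydroxy-4-methoxyphenyl)-7,8-dimethoxy-4H-chromen-4-one | COc1ccc(-c2oc3c(OC)c(OC)cc(OCc4ccccc4)c3c(=O)c2OCc2ccccc2)c(O)c1
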